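I was asked when, within 20 h, this flask held most L, and how much.

| flask | X | G | remark | time |
|---|---|---|---|---|
| south-east | 0.20 M | 0.36 M | run made earlier |  |
| flask | 0.40 M | 0.360 M |  | 20 h |

south-east run (percent of the X charged)

| time / min | L / % | X / % |
|---|---|---|
| 10.0 | 7.2 | 24.3 |
| 15.0 | 10.8 | 12.4 |
| 25.0 | 20.1 | 3.6 |
| 40.0 | 26.7 | 0.9 |
| 80.0 | 33.2 | 0.2 |
| 120 | 33.2 | 0.4 |

(readings scatter by 0.5 percentage points)

* the moment within 20 h at which there is most L
* the amount of L, in percent of the X charged, at that time

In the south-east run L climbed by 13 percentage points from 10.0 min to 25.0 min, overtook X between 15.0 min and 25.0 min, bent between 40.0 min and 80.0 min, and then read 33.2%. At 25.0 min, 76.3% of the charge showed as neither X nor L, so I followed one molecule: it left X for an unseen form, and I assumed it then needed one G to become L. This flask starts with about the same cG as that run, so I drew the same start and put the top at the same knee, near 1.3 h. But its cX of 0.40 M is more than its cG of 0.360 M, which makes G the limiting reagent on that assumption. I therefore carried the stranded share, the chance that a molecule of X finds no G at the fork, 10.0%, and set the top below the south-east level.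

The forecast gave 5 h (range 1.5 h to 20 h) and 31% (range 26% to 35%), holding that “The maximum is a flat plateau, so its timing is loose”. My time was earlier than its time.

The flask peaked at 1.29 h with 28.3%, so the forecast's amount held and its time was 3.88 times too late.

    X → D (k = 8.40 h⁻¹)
    G + D → L (k = 2.80 L mol⁻¹ h⁻¹)
    L ⇌ Z (K = 0.870, k = 0.910 h⁻¹)
    L → Q (k = 0.350 h⁻¹)

X halved in 0.083 h by its own step, while D, with G as charged, took longer, 0.69 h, by its step with G, and at 1.29 h this flask held 47.5% of D beside 28.3% of L. By 200 h this flask held 10.0% of D with G at 0%, against a stranded share of 10.0%. The neighbour with 1.0 M of X had a stranded share of 64.0%, and at 20.0 h, with G at 0%, it held 64.0% of D.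

Readings and results come from a simulation with constants of no real substance.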